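## Retrosynthetic overview

1. Target 21 comes from 20 and 19 by O-demethylation and saponification at the very end. All phenols travel as methyl ethers and the acids as methyl esters.
2. In 19 the C3=C4 alkene and the H on C2 come from the 1,4-dihydronaphthalene 18. Loss of a temporary carboxyl carbon on C4 moves the alkene (allylic transposition).
3. Ring B is the only ring formed (step 8), by an aryne Diels–Alder reaction. C4a and C8a are neighbouring carbons of ring A, and the O atoms on C6 and C7 lie symmetrically to them, so ring A can enter as the symmetric 4,5-dimethoxybenzyne 15. C1–C2–C3–C4, with both carboxyl carbons on the inner atoms C2 and C3, is a 1,3-diene (13).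
4. Diene 13 comes from Stille coupling of stannane 9 (syn-hydrostannation of aryl propiolate 8) with bromobutenolide 12. Its temporary lactone ring holds the C3 carboxyl carbon, the temporary carbon and the menthyloxy acetal centre that steers the aryne; it is opened in step 10.
5. The (E)-enol ether 6 comes from O–H insertion into phenol 3 followed by Still–Gennari olefination with 5. Rings A, C and D are bought.

Key step: step 8

Assumption: the SMILES is read as (1R,2S), with ring C on C1 and the carboxyl group on C2 trans, and as E at the enol ether (aryloxy O trans to ring D); (5S)-5-(d-menthyloxy)furan-2(5H)-one 10 is taken as commercially available, like its enantiomer.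

Locants:
- C1 to C8a are those of the dihydronaphthalene of the target.
- Ring A is C4a–C8a, with O on C6 and C7. Ring B is C1–C4 plus C4a and C8a.
- Ring C is the aryl group on C1. Ring D is the catechol ring of the side chain.
- ArC = 3-{[(E)-2-(3,4-dimethoxyphenyl)-1-(methoxycarbonyl)ethenyl]oxy}-4-methoxyphenyl.

## Route

Step 1
Reactants: 1 methyl 2-[bis(2,2,2-trifluoroethoxy)phosphoryl]acetate
Product: 2 methyl 2-[bis(2,2,2-trifluoroethoxy)phosphoryl]-2-diazoacetate
Conditions: p-ABSA, DBU, MeCN, 0 °C → rt
Reagents that add atoms: 4-acetamidobenzenesulfonyl azide (p-ABSA), CC(=O)Nc1ccc(cc1)S(=O)(=O)N=[N+]=[N-]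
Why: Regitz diazo transfer onto the doubly activated CH2 group, which the trifluoroethyl groups make acidic enough for DBU; no stereocentre is formed.

Step 2
Reactants: 2 methyl 2-[bis(2,2,2-trifluoroethoxy)phosphoryl]-2-diazoacetate; 3 5-iodo-2-methoxyphenol
Product: 4 methyl 2-[bis(2,2,2-trifluoroethoxy)phosphoryl]-2-(5-iodo-2-methoxyphenoxy)acetate (racemic)
Conditions: Rh2(OAc)4 (cat.), toluene, 80 °C, slow addition of 2
Reagents that add atoms: none
Why: Rhodium carbenoid O–H insertion of a diazophosphonoacetate into a phenol, which should outrun attack on the arene or the C–I bond; the new stereocentre is racemic and disappears in step 3.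

Step 3
Reactants: 4 aryloxy phosphonoacetate; 5 3,4-dimethoxybenzaldehyde
Product: 6 methyl (E)-3-(3,4-dimethoxyphenyl)-2-(5-iodo-2-methoxyphenoxy)prop-2-enoate
Conditions: KN(SiMe3)2, 18-crown-6, THF, −78 °C; then 5
Reagents that add atoms: none
Why: In this Still–Gennari variant of the Horner–Wadsworth–Emmons olefination the electron-poor phosphonate under dissociating conditions lets the kinetic adduct collapse before it reverts, which places ring D cis to the ester and trans to the aryloxy oxygen (E), a sense to which α-heteroatom-substituted phosphonoacetates already lean.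

Step 4
Reactants: 6 iodoaryl enol ether; 7 methyl propiolate
Product: 8 methyl 3-ArC-prop-2-ynoate
Conditions: PdCl2(PPh3)2 (cat.), CuI (cat.), K2CO3, THF, 65 °C, excess 7
Reagents that add atoms: none
Why: Sonogashira coupling of an aryl iodide with a propiolate ester, run with an inorganic base so that no amine adds to the alkynoate; the esters and the enol ether are inert.

Step 5
Reactants: 8 methyl 3-ArC-prop-2-ynoate
Product: 9 methyl (E)-3-ArC-2-(tributylstannyl)prop-2-enoate
Conditions: Bu3SnH, Pd(PPh3)4 (cat.), THF, 0 °C → rt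
Reagents that add atoms: tributyltin hydride, CCCC[SnH](CCCC)CCCC
Why: Palladium-catalysed syn-hydrostannation of an aryl alkynoate puts tin α to the ester and H on the benzylic carbon on the same side, so ring C and the ester end cis; the trisubstituted enol ether alkene should not react.

Step 6
Reactants: 10 (5S)-5-[(1S,2R,5S)-menthyloxy]furan-2(5H)-one
Product: 12 (5S)-3-bromo-5-[(1S,2R,5S)-menthyloxy]furan-2(5H)-one, via trans-3,4-dibromolactone 11 (not isolated)
Conditions: Br2, CH2Cl2, 0 °C → rt; then Et3N, 0 °C
Reagents that add atoms: bromine, BrBr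
Why: Anti addition of bromine to the butenolide alkene followed by E1cB loss of HBr (acidic H on the α-carbon, bromide on the β-carbon) is the standard bromination–dehydrobromination route to α-bromobutenolides; the acetal centre is not touched, and recrystallisation should remove any epimer.

Step 7
Reactants: 9 α-stannyl acrylate; 12 bromobutenolide
Product: 13 methyl (Z)-3-ArC-2-{(5S)-5-[(1S,2R,5S)-menthyloxy]-2-oxo-2,5-dihydrofuran-3-yl}prop-2-enoate
Conditions: Pd2(dba)3 (cat.), AsPh3, CuI (cat.), DMF, 50 °C
Reagents that add atoms: none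
Why: Copper-assisted Stille coupling of an α-stannyl acrylate with an α-bromobutenolide goes with retention at both sp2 carbons, so ring C (on C1) and the acetal carbon (on C4) both take outer positions of the diene; the acetal centre is not involved.

Step 8
Reactants: 13 diene; 14 4,5-dimethoxy-2-(trimethylsilyl)phenyl trifluoromethanesulfonate
Product: 16 lactone-bridged (1R,4S)-1,4-dihydronaphthalene cycloadduct (full description in the compound list), via 4,5-dimethoxybenzyne 15 (not isolated)
Conditions: CsF, MeCN/toluene, rt, slow addition of 14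
Reagents that add atoms: none
Why: Fluoride-induced 1,2-elimination of 14 releases 4,5-dimethoxybenzyne 15, which adds across C1 and C4 of the s-cis form of 13 in a concerted, suprafacial [4π+2π] cycloaddition (aryne Diels–Alder reaction). The closest known reaction type is the Diels–Alder reaction of arynes with acyclic and semicyclic acceptor-substituted 1,3-dienes, including auxiliary-controlled versions that give cis-1,4-disubstituted 1,4-dihydronaphthalenes. Ring B is closed by this cycloaddition alone, with C1–C8a and C4–C4a formed together. C1 and C4 arise cis because ring C and the acetal carbon both occupy outer diene positions (both inner positions are H), and their absolute sense follows from approach of the aryne to the face of the flat butenolide opposite to the menthyloxy group on the acetal carbon directly attached to C4, so that the (5S)-acetal leads to (1R). No regiochemistry arises, because each carbon of the triple bond has a CH beside it and the two methoxy groups lie mirror-symmetrically to it. Chemoselectivity rests on 13 offering only one 4π unit with H on both inner positions, whereas the enol ether alkene is trisubstituted and acceptor-bearing, and slow addition keeps the aryne too dilute to abstract hydrogen from the adduct.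

Step 9
Reactants: 16 cycloadduct
Product: 17 lactol (anomeric mixture, in equilibrium with its open aldehyde acid form)
Conditions: TFA/H2O/THF, 40 °C, argon
Reagents that add atoms: water, O
Why: Acid hydrolysis of the mixed acetal (pseudo-ester) frees the lactol and the auxiliary alcohol, while the methyl esters, aryl methyl ethers and the acceptor-substituted enol ether should stay; the acidic medium avoids enolisation at C4, C1 and C4 are untouched, and the anomeric centre is of no consequence.

Step 10
Reactants: 17 lactol
Product: 18 (1R,4S)-1-ArC-6,7-dimethoxy-2-(methoxycarbonyl)-1,4-dihydronaphthalene-3,4-dicarboxylic acid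
Conditions: NaClO2, NaH2PO4, 2-methyl-2-butene, t-BuOH/THF/H2O, 0 °C → rt
Reagents that add atoms: sodium chlorite, [Na+].[O-]Cl=O
Why: Pinnick oxidation of the aldehyde tautomer of the lactol in a weakly acidic buffer does not enolise C4, and 2-methyl-2-butene keeps HOCl away from the electron-rich rings.

Step 11
Reactants: 18 diacid
Product: 19 (1R,2S)-1-ArC-6,7-dimethoxy-2-(methoxycarbonyl)-1,2-dihydronaphthalene-3-carboxylic acid
Conditions: pyridine, toluene, 80 °C, argon
Reagents that add atoms: none
Why: 18 is a β,γ-unsaturated, vinylogous malonic acid, so retro-ene-type loss of CO2 from the C4 carboxyl group (decarboxylation with allylic transposition) moves the alkene to C3=C4 and delivers H to C2 on the face that carried that carboxyl group, which is the face of ring C, leaving the C2 ester trans to ring C (2S); this trans isomer is also the thermodynamic one at the epimerisable C2, so a stepwise path through the dienolate converges on it.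

Step 12
Reactants: 19 half ester
Product: 20 (1R,2S)-1-{3-[(E)-1-carboxy-2-(3,4-dimethoxyphenyl)ethenyl]oxy-4-methoxyphenyl}-6,7-dimethoxy-1,2-dihydronaphthalene-2,3-dicarboxylic acid
Conditions: LiOH, THF/MeOH/H2O, 40 °C; then 1 M HCl
Reagents that add atoms: lithium hydroxide, [Li+].[OH-]
Why: Saponification of the two methyl esters; H on C1 is not acidic in the 1,2-dihydronaphthalene, and C2, the only epimerisable centre, already sits in its more stable trans arrangement.

Step 13
Reactants: 20 triacid pentamethyl ether
Product: 21 target, (1R,2S)-1-{3-[(E)-1-carboxy-2-(3,4-dihydroxyphenyl)ethenyl]oxy-4-hydroxyphenyl}-6,7-dihydroxy-1,2-dihydronaphthalene-2,3-dicarboxylic acid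
Conditions: BBr3 (excess), CH2Cl2, −78 → 0 °C; then H2O; reversed-phase purification under argon
Reagents that add atoms: none
Why: In this Lewis acid cleavage of the five aryl methyl ethers bromide attacks the methyl carbons, whereas the aryl vinyl ether offers no sp3 C–O carbon and neither stereocentre bears a leaving group.

## Compound list

1 | methyl 2-[bis(2,2,2-trifluoroethoxy)phosphoryl]acetate | COC(=O)CP(=O)(OCC(F)(F)F)OCC(F)(F)F | starting material
2 | methyl 2-[bis(2,2,2-trifluoroethoxy)phosphoryl]-2-diazoacetate | COC(=O)C(=[N+]=[N-])P(=O)(OCC(F)(F)F)OCC(F)(F)F | intermediate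
3 | 5-iodo-2-methoxyphenol | COc1ccc(I)cc1O | starting material
4 | methyl 2-[bis(2,2,2-trifluoroethoxy)phosphoryl]-2-(5-iodo-2-methoxyphenoxy)acetate, racemic | COC(=O)C(Oc1cc(I)ccc1OC)P(=O)(OCC(F)(F)F)OCC(F)(F)F | intermediate
5 | 3,4-dimethoxybenzaldehyde | COc1ccc(C=O)cc1OC | starting material
6 | methyl (E)-3-(3,4-dimethoxyphenyl)-2-(5-iodo-2-methoxyphenoxy)prop-2-enoate (ester cis to ring D) | COc1ccc(I)cc1O/C(=C/c1ccc(OC)c(OC)c1)C(=O)OC | intermediate
7 | methyl propiolate | C#CC(=O)OC | starting material
8 | methyl 3-ArC-prop-2-ynoate | COC(=O)C#Cc1ccc(OC)c(O/C(=C/c2ccc(OC)c(OC)c2)C(=O)OC)c1 | intermediate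
9 | methyl (E)-3-ArC-2-(tributylstannyl)prop-2-enoate (ring C cis to ester) | COC(=O)/C(=C\c1ccc(OC)c(O/C(=C/c2ccc(OC)c(OC)c2)C(=O)OC)c1)[Sn](CCCC)(CCCC)CCCC | intermediate
10 | (5S)-5-[(1S,2R,5S)-menthyloxy]furan-2(5H)-one | O=C1C=C[C@@H](O[C@H]2C[C@@H](C)CC[C@@H]2C(C)C)O1 | starting material
11 | trans-3,4-dibromo-(5S)-5-(d-menthyloxy)dihydrofuran-2(3H)-one (Br on the β-carbon trans to O-menthyl) | O=C1[C@@H](Br)[C@H](Br)[C@@H](O[C@H]2C[C@@H](C)CC[C@@H]2C(C)C)O1 | intermediate
12 | (5S)-3-bromo-5-[(1S,2R,5S)-menthyloxy]furan-2(5H)-one | O=C1C(Br)=C[C@@H](O[C@H]2C[C@@H](C)CC[C@@H]2C(C)C)O1 | intermediate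
13 | methyl (Z)-3-ArC-2-{(5S)-5-(d-menthyloxy)-2-oxo-2,5-dihydrofuran-3-yl}prop-2-enoate (ring C cis to ester) | COC(=O)/C(=C\c1ccc(OC)c(O/C(=C/c2ccc(OC)c(OC)c2)C(=O)OC)c1)C1=C[C@@H](O[C@H]2C[C@@H](C)CC[C@@H]2C(C)C)OC1=O | intermediate
14 | 4,5-dimethoxy-2-(trimethylsilyl)phenyl trifluoromethanesulfonate | COc1cc(OS(=O)(=O)C(F)(F)F)c(cc1OC)[Si](C)(C)C | starting material
15 | 4,5-dimethoxybenzyne | COC1=CC#CC=C1OC | intermediate
16 | methyl (1R,4S)-1-ArC-6,7-dimethoxy-1,4-dihydronaphthalene-2-carboxylate with C3 and C4 bridged as C3–C(=O)–O–CH(O-d-menthyl)–C4; acetal carbon (S); ring C and the acetal carbon cis on ring B; H-4 cis to O-menthyl on the lactone ring | COc1ccc(cc1O/C(=C/c1ccc(OC)c(OC)c1)C(=O)OC)[C@@H]1c2cc(OC)c(OC)cc2[C@@H]2[C@@H](O[C@H]3C[C@@H](C)CC[C@@H]3C(C)C)OC(=O)C2=C1C(=O)OC | intermediate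
17 | lactol of 16 (OH in place of O-menthyl, anomeric mixture) | COc1ccc(cc1O/C(=C/c1ccc(OC)c(OC)c1)C(=O)OC)[C@@H]1c2cc(OC)c(OC)cc2[C@@H]2C(O)OC(=O)C2=C1C(=O)OC | intermediate
18 | (1R,4S)-1-ArC-6,7-dimethoxy-2-(methoxycarbonyl)-1,4-dihydronaphthalene-3,4-dicarboxylic acid (ring C and the C4 carboxyl group cis) | COc1ccc(cc1O/C(=C/c1ccc(OC)c(OC)c1)C(=O)OC)[C@@H]1c2cc(OC)c(OC)cc2[C@H](C(=O)O)C(C(=O)O)=C1C(=O)OC | intermediate
19 | (1R,2S)-1-ArC-6,7-dimethoxy-2-(methoxycarbonyl)-1,2-dihydronaphthalene-3-carboxylic acid (trans) | O=C(O)C1=Cc2cc(OC)c(OC)cc2[C@@H](c2ccc(OC)c(O/C(=C/c3ccc(OC)c(OC)c3)C(=O)OC)c2)[C@@H]1C(=O)OC | intermediate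
20 | (1R,2S)-triacid pentamethyl ether | O=C(O)C1=Cc2cc(OC)c(OC)cc2[C@@H](c2ccc(OC)c(O/C(=C/c3ccc(OC)c(OC)c3)C(=O)O)c2)[C@@H]1C(=O)O | intermediate
21 | CNP0241205.1 | O=C(O)C1=Cc2cc(O)c(O)cc2[C@@H](c2ccc(O)c(O/C(=C/c3ccc(O)c(O)c3)C(=O)O)c2)[C@@H]1C(=O)O | target

## Step count and risks

Total step count: 13. Longest linear sequence: 12 steps (steps 1–5 and 7–13, starting from 1).

**Step 8.**
- What may go wrong: the diene is tetrasubstituted and carries two acceptors. Cycloaddition may therefore be slower than self-consumption of the aryne, slower than hydrogen transfer from the adduct to the aryne (aromatisation of ring B), or slower than fluoride-induced proton shifts and epimerisation at the acetal carbon.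
- Fallback (sets out from 9, comes back at 20): the temporary carbon and the auxiliary are given up for a slimmer diene and a resolution.
- Stille coupling of 9 with methyl 2-bromoacrylate (C=C(Br)C(=O)OC) under the conditions of step 7 should give dimethyl (Z)-2-(ArC-methylidene)-3-methylidenebutanedioate F1, whose free CH2 terminus is far more open.
- Diels–Alder reaction of F1 with 15 (from 14 and CsF) should give racemic dimethyl 1-ArC-6,7-dimethoxy-1,4-dihydronaphthalene-2,3-dicarboxylate F2.
- DBU in CH2Cl2 should remove the well-aligned pseudoaxial H on C4. H-1 lies pseudoequatorial because ring C is pseudoaxial. Protonation and equilibration at C2 should then give racemic trans-dimethyl 1-ArC-6,7-dimethoxy-1,2-dihydronaphthalene-2,3-dicarboxylate F3.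
- Separation on a chiral stationary phase gives the (1R,2S)-diester F4, and LiOH as in step 12 gives 20.

**Step 11.**
- What may go wrong: a proton shift from C4 may bring the ring alkene into conjugation with the C4 carboxyl group before CO2 is lost, after which decarboxylation stops. Traces of air may aromatise ring B.
- Fallback (sets out from 17, comes back at 19): the temporary carbon is removed at the aldehyde level under neutral conditions.
- Tsuji–Wilkinson decarbonylation of the open aldehyde form of 17 with RhCl(PPh3)3 (1 equiv) in refluxing toluene should give (1R)-1-ArC-6,7-dimethoxy-2-(methoxycarbonyl)-1,4-dihydronaphthalene-3-carboxylic acid F5.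
- DBU (more than 2 equiv, CH2Cl2, rt) should then shift the alkene by deprotonation at C4 and protonation at C2, with equilibration to the trans isomer 19.

**Step 3.**
- What may go wrong: reversal of the kinetic adducts, or later equilibration, may erode the geometry toward the more stable isomer with ring D trans to the ester.
- Fallback (sets out from 7 and 3, comes back at 6): the alkene geometry is fixed by a stereospecific addition instead of an olefination.
- Sonogashira coupling of 7 with 4-iodo-1,2-dimethoxybenzene (COc1ccc(I)cc1OC) as in step 4 should give methyl 3-(3,4-dimethoxyphenyl)prop-2-ynoate F6.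
- syn-Hydrostannation as in step 5 should give methyl (E)-3-(3,4-dimethoxyphenyl)-2-(tributylstannyl)prop-2-enoate F7.
- Iododestannylation (I2, CH2Cl2, 0 °C) with retention should give methyl (E)-3-(3,4-dimethoxyphenyl)-2-iodoprop-2-enoate F8.
- Ullmann-type vinylation of phenol 3 (CuI, N,N-dimethylglycine, Cs2CO3, dioxane, 60 °C) goes with retention and should engage the activated vinyl iodide below the temperature at which the aryl iodide of 3 reacts. It should give 6.

Further compounds
F1 | step 8 | dimethyl (Z)-2-(ArC-methylidene)-3-methylidenebutanedioate | COC(=O)/C(=C\c1ccc(OC)c(O/C(=C/c2ccc(OC)c(OC)c2)C(=O)OC)c1)C(=C)C(=O)OC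
F2 | step 8 | racemic dimethyl 1-ArC-6,7-dimethoxy-1,4-dihydronaphthalene-2,3-dicarboxylate | COC(=O)C1=C(C(=O)OC)C(c2ccc(OC)c(O/C(=C/c3ccc(OC)c(OC)c3)C(=O)OC)c2)c2cc(OC)c(OC)cc2C1
F3 | step 8 | racemic trans-dimethyl 1-ArC-6,7-dimethoxy-1,2-dihydronaphthalene-2,3-dicarboxylate (both enantiomers) | COC(=O)C1=Cc2cc(OC)c(OC)cc2[C@@H](c2ccc(OC)c(O/C(=C/c3ccc(OC)c(OC)c3)C(=O)OC)c2)[C@@H]1C(=O)OC.COC(=O)C1=Cc2cc(OC)c(OC)cc2[C@H](c2ccc(OC)c(O/C(=C/c3ccc(OC)c(OC)c3)C(=O)OC)c2)[C@H]1C(=O)OC
F4 | step 8 | dimethyl (1R,2S)-1-ArC-6,7-dimethoxy-1,2-dihydronaphthalene-2,3-dicarboxylate | COC(=O)C1=Cc2cc(OC)c(OC)cc2[C@@H](c2ccc(OC)c(O/C(=C/c3ccc(OC)c(OC)c3)C(=O)OC)c2)[C@@H]1C(=O)OC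
F5 | step 11 | (1R)-1-ArC-6,7-dimethoxy-2-(methoxycarbonyl)-1,4-dihydronaphthalene-3-carboxylic acid | COc1ccc(cc1O/C(=C/c1ccc(OC)c(OC)c1)C(=O)OC)[C@@H]1c2cc(OC)c(OC)cc2CC(C(=O)O)=C1C(=O)OC
F6 | step 3 | methyl 3-(3,4-dimethoxyphenyl)prop-2-ynoate | COC(=O)C#Cc1ccc(OC)c(OC)c1
F7 | step 3 | methyl (E)-3-(3,4-dimethoxyphenyl)-2-(tributylstannyl)prop-2-enoate | COC(=O)/C(=C\c1ccc(OC)c(OC)c1)[Sn](CCCC)(CCCC)CCCC
F8 | step 3 | methyl (E)-3-(3,4-dimethoxyphenyl)-2-iodoprop-2-enoate | COC(=O)/C(I)=C\c1ccc(OC)c(OC)c1
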